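## Analysis of the target

The target (26 in the numbering below) is a flavonol, a 2-aryl-3-hydroxy-4H-chromen-4-one made of the benzo ring A, the pyranone ring C and a 4-hydroxyphenyl ring B on C2. All three rings are planar, so there is no stereocentre and no stereochemical problem. Ring A is pentasubstituted: oxygen sits on C5, C6 and C7 and, as the ring oxygen O1, on C8a; the C4 carbonyl carbon sits on C4a; only C8 carries hydrogen. Of the five hydroxyl-type oxygens (O3, O5, O6, O7, O4') exactly one, O7, carries the sulfate, and it lies next to the free C6 hydroxyl. The aryl hydrogen sulfate is the delicate group: acid hydrolyses it and it makes the molecule very polar, so it has to come late and the last deprotection has to be neutral. The unmasked 5,6-dihydroxy array is also easily oxidised. The difficulty is therefore regiochemical: four contiguous heteroatoms must be placed on ring A, and O7 must remain distinguishable from O5 and O6 to the end. The plan rests on the fact that C6–O and C8a–O are para, so ring A is a hydroquinone flanked by two more oxygens (C5, C7) and one carbon substituent (C4a). Thermal ring expansion of a squaric-acid-derived 4-alkenyl-4-hydroxycyclobutenone gives exactly this pattern, with each oxygen coming from a different building block.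

## Retrosynthetic reasoning

**Benzyl C–O bonds and the O7–S bond.** Target 26 is traced to the tetrabenzyl sulfate salt 24 by cutting the four benzylic C–O bonds last, because hydrogenolysis is the deprotection an aryl sulfate salt survives. Cutting O7–S then leads to phenol 23, whose only free hydroxyl is O7. The forward steps must sulfate without a competing hydroxyl and debenzylate without hydrolysing the sulfate.

**O7–tert-butyl bond.** Phenol 23 comes from the tert-butyl ether 22. tert-Butyl is chosen for O7 because it leaves by acid-induced ionisation while the benzyl ethers do not, and because it can be brought into ring A on a vinyl ether.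

**C3–O bond.** Ether 22 is the benzyl ether of flavonol 21, and 21 is traced to flavone 19 through the C2=C3 epoxide 20. O3 is introduced after ring C exists, and not by oxidative closure of an open-chain enone, because a C5 substituent is known to divert such closures toward five-membered-ring products.

**Ring C: O1–C2, then C2–C3.** Flavone 19 is opened at O1–C2 to the 1,3-diketone 18 (forward: cyclodehydration). Diketone 18 is cut at C2–C3 into acetophenone 16 and acid chloride 17, which supplies C2 and ring B. These cuts need only a phenol with an ortho C2 unit, which is what the ring expansion delivers.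

**O6–benzyl bond and the acetyl group.** Acetophenone 16 comes from the dihydroxyacetophenone 15; the forward step must alkylate the hydroxyl that is not hydrogen-bonded to the ketone. The acetyl group of 15 is a hydrolysed 1-ethoxyvinyl group, which leads to hydroquinone 14.

**Ring A: C8–C8a bond (key disconnection).** Hydroquinone 14 is traced through dienone 13 and dienylketene 12 to cyclobutenone 11. This cut is preferred over any aromatic substitution on a preformed ring because it leaves no regiochemical choice: the ketene carbonyl becomes the C8a hydroxyl, the carbinol becomes the C6 hydroxyl, the squarate ether becomes O5 and the vinyl ether oxygen becomes O7. The forward reaction has to open the four-membered ring with the hydroxyl turning outward and then close the six-membered ring.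

**C6–C7 bond.** Cyclobutenone 11 is cut between the carbinol carbon and the vinyl carbon into cyclobutenedione 8 and organolithium 10, made from tert-butyl vinyl ether 9. The forward addition must go to the ketone-like carbonyl of 8 and not to the vinylogous ester carbonyl.

**C4–C4a bond and the squarate.** Dione 8 is traced to dibenzyl squarate 3 and organolithium 5, made from ethyl vinyl ether 4, by addition and carbonyl transposition through 6 and 7. Squarate 3 comes from squaric acid 1 and benzyl alcohol 2. The order of the two additions alone fixes which ring A position each substituent takes.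

## Alternatives that were turned down

**Alternative 1: copper-mediated closure of ring C at O1–C8a.**
- Disconnection and key step: the O1–C8a bond is cut, leading to the enolisable bromo diketone 2-(benzyloxy)-1-[3-(benzyloxy)-6-bromo-2,4-bis(methoxymethoxy)phenyl]-3-[4-(benzyloxy)phenyl]propane-1,3-dione A1. An Ullmann-type coupling (CuI, 1,10-phenanthroline, Cs2CO3) would join the enolate oxygen to the brominated carbon and give 3,6-bis(benzyloxy)-2-[4-(benzyloxy)phenyl]-5,7-bis(methoxymethoxy)-4H-chromen-4-one A2.
- For: the C3 oxygen is already in place, so the late epoxidation and benzylation of the chosen route are saved, and the route is convergent. On these points it is stronger.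
- Against: A1 needs a pentasubstituted bromoarene with the acyl group, bromine and three oxygens placed by aromatic substitution, which is the regiochemical problem the chosen route avoids. The coupling would have to occur at a doubly ortho-substituted, electron-rich C–Br bond with a hindered enolate that can also arylate at carbon or fragment by retro-Claisen cleavage.
- Comparison: in A2, O5 and O7 carry the same group, so selective sulfation would depend on the hydrogen-bonded 5-hydroxyl staying inert. The chosen route instead gives O7 a unique, separately removable group.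

**Alternative 2: carbene-catalysed crossed benzoin closing ring C at C3–C4.**
- Disconnection and key step: the C3–C4 bond is cut, leading to the racemic dialdehyde 3-(benzyloxy)-6-{1-[4-(benzyloxy)phenyl]-2-oxoethoxy}-2,4-bis(methoxymethoxy)benzaldehyde A3. A triazolium-derived carbene would turn the aromatic aldehyde into an acyl anion equivalent that adds to the aliphatic aldehyde, giving trans-6-(benzyloxy)-2-[4-(benzyloxy)phenyl]-3-hydroxy-5,7-bis(methoxymethoxy)chroman-4-one A4.
- For: one metal-free catalytic step forms the C4 ketone and the C3 hydroxyl together, which is more direct than the two-stage oxygenation of the chosen route.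
- Against: A4 has two stereocentres that the planar target does not need, so a dehydrogenation must follow. The α-aryloxy arylacetaldehyde in A3 can enolise and eliminate the phenoxide. The carbene would have to attack the hindered, doubly ortho-oxygenated aromatic aldehyde in preference to the aliphatic one, or the regioisomeric ketol results. Ring A again comes from aromatic substitution, with O5 and O7 undifferentiated.
- Comparison: the chosen route is longer after ring closure, but it creates no stereocentre that must be erased and its ring-forming step has no chemoselectivity choice.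

**Alternative 3: Friedel–Crafts closure of ring C at C4–C4a.**
- Disconnection and key step: the C4–C4a bond is cut, leading to (2E)-2-(benzyloxy)-3-[4-(benzyloxy)phenyl]-3-[4-(benzyloxy)-3,5-bis(prop-2-enyloxy)phenoxy]prop-2-enoic acid A5. A mixed anhydride formed with (CF3CO)2O would acylate the phenoxy ring and give 3,6-bis(benzyloxy)-2-[4-(benzyloxy)phenyl]-5,7-bis(prop-2-enyloxy)-4H-chromen-4-one A6.
- For: the phenoxy ring of A5 is symmetrical, so both ortho positions are equivalent and the acylation cannot go to the wrong carbon; the ring is electron-rich and O3 is in place. On regiochemical simplicity of ring closure it matches the chosen route, and it is more convergent.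
- Against: the tetrasubstituted aryloxyacrylic acid A5 must be made with the aryloxy group cis to the carboxyl, for which there is no simple addition route. The closure liberates strong acid in the presence of allyl and benzyl aryl ethers. The symmetry makes O5 and O7 identical in A6.
- Comparison: the chosen route has the longer linear sequence and a late C3 oxidation. In exchange it takes ring A from a four-carbon building block with all four oxygens distinct from the moment the ring forms.

Key step: step 4

Assumption: the target is taken as the free hydrogen sulfate as drawn; because aryl hydrogen sulfates are normally handled as salts, the sulfate is carried as its triethylammonium salt and the proton form is released only in the last operation.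

## Route

Step 1
Reactants: 1 squaric acid; 2 benzyl alcohol
Product: 3 3,4-bis(benzyloxy)cyclobut-3-ene-1,2-dione (dibenzyl squarate)
Conditions: 2 (2.5 equiv), toluene, reflux, Dean–Stark
Reagents that add atoms: none
Why: Squaric acid is a vinylogous carboxylic acid strong enough to catalyse its own Fischer-type esterification, and azeotropic removal of water drives both hydroxyls to the ester, as in the usual preparations of dialkyl squarates.

Step 2
Reactants: 3 dibenzyl squarate; 4 ethyl vinyl ether
Product: 8 3-(benzyloxy)-4-(1-ethoxyethenyl)cyclobut-3-ene-1,2-dione, via 1-ethoxyethenyllithium 5 (not isolated), via lithium alkoxide adduct 6 (not isolated), via tertiary trifluoroacetate 7 (not isolated)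
Conditions: t-BuLi, 4 (excess), THF, −78 → 0 °C; then 3, THF, −78 °C; (CF3CO)2O, −78 °C; aq. NaHCO3, 0 °C
Reagents that add atoms: water, O
Why: α-Lithiation of the vinyl ether gives an acyl anion equivalent that adds once, 1,2, to a squarate carbonyl; O-trifluoroacetylation makes the alkoxide a leaving group, and on aqueous quench allylic ionisation and hydrolysis at the benzyloxy-bearing terminus release benzyl alcohol and give the 3-alkoxy-4-substituted cyclobutenedione (squarate addition with 1,3-carbonyl transposition). The ethoxyvinyl group is conjugated to the dione and so resists protonation in the buffered quench.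

Step 3
Reactants: 8 3-(benzyloxy)-4-(1-ethoxyethenyl)cyclobut-3-ene-1,2-dione; 9 tert-butyl vinyl ether
Product: 11 3-(benzyloxy)-4-(1-tert-butoxyethenyl)-2-(1-ethoxyethenyl)-4-hydroxycyclobut-2-en-1-one (racemic), via 1-tert-butoxyethenyllithium 10 (not isolated)
Conditions: t-BuLi, 9 (excess), THF, −78 → 0 °C; then 8, THF, −78 °C; aq. NH4Cl
Reagents that add atoms: none
Why: tert-Butyl vinyl ether should undergo the same oxygen-directed α-deprotonation as methyl and ethyl vinyl ether, and excess ether ensures no tert-butyllithium remains. In 8 the carbonyl next to the ethoxyvinyl-bearing carbon is a vinylogous ester and is deactivated, so the organolithium adds 1,2 to the ketone-like carbonyl next to the benzyloxy-bearing carbon; the new stereocentre is formed racemic and is destroyed in step 4.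

Step 4
Reactants: 11 3-(benzyloxy)-4-(1-tert-butoxyethenyl)-2-(1-ethoxyethenyl)-4-hydroxycyclobut-2-en-1-one
Product: 14 3-(benzyloxy)-5-tert-butoxy-2-(1-ethoxyethenyl)benzene-1,4-diol, via dienylketene 12 (not isolated), via cyclohexadienone 13 (not isolated)
Conditions: toluene (degassed, 0.02 M), 110 °C, Ar
Reagents that add atoms: none
Why: Heat opens the cyclobutenone of 11 by a conrotatory four-electron electrocyclic cleavage of the bond between the carbonyl carbon (future C8a) and the carbinol carbon (future C6), giving the (Z)-dienylketene 12. The ketene carbon and the terminal CH2 of the tert-butoxyvinyl group (future C8) then join in a thermally allowed disrotatory six-electron electrocyclisation, which forms the C8–C8a bond and closes the six-membered carbocycle, ring A, as dienone 13. Enolisation of 13 gives the aromatic hydroquinone 14 and makes the sequence irreversible; this is the Moore rearrangement of 4-alkenyl-4-hydroxycyclobutenones, here with a 1-alkoxyvinyl group as the alkenyl partner. No stereocentre is created and the single stereocentre of racemic 11 disappears, so 11 need not be resolved. The selectivity required is torquoselectivity: the hydroxyl must rotate outward and the alkoxyvinyl group inward so that the vinyl group lies cis to the ketene, and a donor such as hydroxyl prefers outward rotation, which is the normal behaviour of 4-hydroxycyclobutenones and keeps the ketene from being captured by the hydroxyl. Regiochemistry needs no control here because the positions of O5, O6, O7, O8a and the C4a substituent were fixed by the order of the additions in steps 2 and 3. The ethoxyvinyl group next to the ketene carbon is a spectator, since its only pericyclic option is a reversible four-electron closure to a cyclobutenone while aromatisation drains the dienylketene. Dilute, oxygen-free conditions are used because 14 is an electron-rich hydroquinone, and it is taken into step 5 without chromatography.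

Step 5
Reactants: 14 3-(benzyloxy)-5-tert-butoxy-2-(1-ethoxyethenyl)benzene-1,4-diol
Product: 15 1-[2-(benzyloxy)-4-tert-butoxy-3,6-dihydroxyphenyl]ethan-1-one
Conditions: pyridinium p-toluenesulfonate (cat.), acetone/H2O, rt, Ar
Reagents that add atoms: water, O
Why: Enol ether hydrolysis: the ethoxyvinyl group is protonated at its terminal carbon far faster than an aryl tert-butyl or benzyl ether ionises, so mild aqueous acid unmasks only the acetyl group. The new ketone then ties the adjacent phenol into a hydrogen bond and makes the ring less prone to oxidation.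

Step 6
Reactants: 15 1-[2-(benzyloxy)-4-tert-butoxy-3,6-dihydroxyphenyl]ethan-1-one
Product: 16 1-[2,3-bis(benzyloxy)-4-tert-butoxy-6-hydroxyphenyl]ethan-1-one
Conditions: BnBr (1.05 equiv), K2CO3, DMF, rt, Ar
Reagents that add atoms: benzyl bromide, BrCc1ccccc1
Why: Williamson etherification; the phenol ortho to the acetyl group is held in an intramolecular hydrogen bond and is poorly nucleophilic, so one equivalent of benzyl bromide should alkylate the other hydroxyl, as in the selective 5-O-alkylation of 2,5-dihydroxyacetophenone.

Step 7
Reactants: 16 1-[2,3-bis(benzyloxy)-4-tert-butoxy-6-hydroxyphenyl]ethan-1-one; 17 4-(benzyloxy)benzoyl chloride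
Product: 18 1-[2,3-bis(benzyloxy)-4-tert-butoxy-6-hydroxyphenyl]-3-[4-(benzyloxy)phenyl]propane-1,3-dione
Conditions: LiN(SiMe3)2 (3.2 equiv), THF, −78 °C; then 17, −78 °C → rt; aq. NH4Cl
Reagents that add atoms: none
Why: Excess LiN(SiMe3)2 forms the phenoxide–enolate dianion, whose carbon terminus is the more reactive site toward the acid chloride (Claisen-type C-acylation, a one-flask equivalent of the Baker–Venkataraman sequence). The third equivalent of base deprotonates the product diketone so that proton transfer does not stop the reaction.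

Step 8
Reactants: 18 1-[2,3-bis(benzyloxy)-4-tert-butoxy-6-hydroxyphenyl]-3-[4-(benzyloxy)phenyl]propane-1,3-dione
Product: 19 5,6-bis(benzyloxy)-2-[4-(benzyloxy)phenyl]-7-tert-butoxy-4H-chromen-4-one
Conditions: NaOAc, AcOH, 90 °C
Reagents that add atoms: none
Why: Acid-catalysed cyclodehydration: the phenol adds to the aroyl carbonyl to form the six-membered hemiketal, which loses water to give the chromone. Buffered acetic acid is chosen because the tert-butyl ether, deactivated by the para acyl group, and the benzyl ethers should tolerate it.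

Step 9
Reactants: 19 5,6-bis(benzyloxy)-2-[4-(benzyloxy)phenyl]-7-tert-butoxy-4H-chromen-4-one
Product: 21 5,6-bis(benzyloxy)-2-[4-(benzyloxy)phenyl]-7-tert-butoxy-3-hydroxy-4H-chromen-4-one, via flavone 2,3-epoxide 20 (not isolated)
Conditions: dimethyldioxirane (acetone solution), CH2Cl2, 0 °C → rt; then pyridinium p-toluenesulfonate (cat.), CH2Cl2, rt
Reagents that add atoms: dimethyldioxirane, CC1(C)OO1
Why: Dimethyldioxirane epoxidises the C2=C3 bond of 5-alkoxyflavones; the acetal-like epoxide then ionises at C2 under mild acid and loses the C3 hydrogen to give the 3-hydroxyflavone. The stereocentres of the racemic epoxide are lost in this isomerisation.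

Step 10
Reactants: 21 5,6-bis(benzyloxy)-2-[4-(benzyloxy)phenyl]-7-tert-butoxy-3-hydroxy-4H-chromen-4-one
Product: 22 3,5,6-tris(benzyloxy)-2-[4-(benzyloxy)phenyl]-7-tert-butoxy-4H-chromen-4-one
Conditions: BnBr, K2CO3, DMF, 40 °C
Reagents that add atoms: benzyl bromide, BrCc1ccccc1
Why: Williamson etherification of the only free hydroxyl; protecting O3 removes any competition with O7 in the sulfation.

Step 11
Reactants: 22 3,5,6-tris(benzyloxy)-2-[4-(benzyloxy)phenyl]-7-tert-butoxy-4H-chromen-4-one
Product: 23 3,5,6-tris(benzyloxy)-2-[4-(benzyloxy)phenyl]-7-hydroxy-4H-chromen-4-one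
Conditions: CF3CO2H/CH2Cl2 (1:4), 0 °C
Reagents that add atoms: none
Why: Acidolysis by the SN1 path: protonation at O7 and loss of the tert-butyl cation as isobutene. Primary benzyl aryl ethers need much stronger acid or an added nucleophile, so a short reaction at 0 °C should leave them intact.

Step 12
Reactants: 23 3,5,6-tris(benzyloxy)-2-[4-(benzyloxy)phenyl]-7-hydroxy-4H-chromen-4-one
Product: 24 triethylammonium 3,5,6-tris(benzyloxy)-2-[4-(benzyloxy)phenyl]-4-oxo-4H-chromen-7-yl sulfate
Conditions: SO3·NEt3, DMF, 50 °C
Reagents that add atoms: sulfur trioxide–triethylamine complex, CC[N+](CC)(CC)S(=O)(=O)[O-]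
Why: O-Sulfation of a phenol with a sulfur trioxide amine complex; 23 has a single, acidic free hydroxyl, so no selectivity question arises and the product forms directly as the triethylammonium salt.

Step 13
Reactants: 24 triethylammonium 3,5,6-tris(benzyloxy)-2-[4-(benzyloxy)phenyl]-4-oxo-4H-chromen-7-yl sulfate
Product: 26 3,5,6-trihydroxy-2-(4-hydroxyphenyl)-4-oxo-4H-chromen-7-yl hydrogen sulfate, via debenzylated triethylammonium salt 25 (not isolated)
Conditions: H2 (1 atm), Pd/C, THF/MeOH, rt; then sulfonic acid resin (H+ form), H2O/MeOH, 0 °C, freeze-drying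
Reagents that add atoms: none
Why: Hydrogenolysis of the four benzyl ethers over palladium on carbon should leave the aryl sulfate and the chromone double bond untouched. Cold passage through a sulfonic acid resin exchanges the triethylammonium ion for a proton.

## Compound list

1 | squaric acid (3,4-dihydroxycyclobut-3-ene-1,2-dione) | OC1=C(O)C(=O)C1=O | starting material
2 | benzyl alcohol | OCc1ccccc1 | starting material
3 | 3,4-bis(benzyloxy)cyclobut-3-ene-1,2-dione (dibenzyl squarate) | O=C1C(=O)C(OCc2ccccc2)=C1OCc1ccccc1 | intermediate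
4 | ethyl vinyl ether | C=COCC | starting material
5 | 1-ethoxyethenyllithium | [Li]C(=C)OCC | intermediate (not isolated)
6 | lithium 2,3-bis(benzyloxy)-1-(1-ethoxyethenyl)-4-oxocyclobut-2-en-1-olate (racemic) | [Li+].[O-]C1(C(=C)OCC)C(OCc2ccccc2)=C(OCc2ccccc2)C1=O | intermediate (not isolated)
7 | 2,3-bis(benzyloxy)-1-(1-ethoxyethenyl)-4-oxocyclobut-2-en-1-yl trifluoroacetate (racemic) | O=C(OC1(C(=C)OCC)C(OCc2ccccc2)=C(OCc2ccccc2)C1=O)C(F)(F)F | intermediate (not isolated)
8 | 3-(benzyloxy)-4-(1-ethoxyethenyl)cyclobut-3-ene-1,2-dione | C=C(OCC)C1=C(OCc2ccccc2)C(=O)C1=O | intermediate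
9 | tert-butyl vinyl ether | C=COC(C)(C)C | starting material
10 | 1-tert-butoxyethenyllithium | [Li]C(=C)OC(C)(C)C | intermediate (not isolated)
11 | 3-(benzyloxy)-4-(1-tert-butoxyethenyl)-2-(1-ethoxyethenyl)-4-hydroxycyclobut-2-en-1-one (racemic) | C=C(OCC)C1=C(OCc2ccccc2)C(O)(C(=C)OC(C)(C)C)C1=O | intermediate
12 | (3Z)-3-(benzyloxy)-5-tert-butoxy-2-(1-ethoxyethenyl)-4-hydroxyhexa-1,3,5-trien-1-one (dienylketene) | O=C=C(C(=C)OCC)/C(OCc1ccccc1)=C(/O)C(=C)OC(C)(C)C | intermediate (not isolated)
13 | 3-(benzyloxy)-5-tert-butoxy-2-(1-ethoxyethenyl)-4-hydroxycyclohexa-2,4-dien-1-one | C=C(OCC)C1=C(OCc2ccccc2)C(O)=C(OC(C)(C)C)CC1=O | intermediate (not isolated)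
14 | 3-(benzyloxy)-5-tert-butoxy-2-(1-ethoxyethenyl)benzene-1,4-diol | C=C(OCC)c1c(O)cc(OC(C)(C)C)c(O)c1OCc1ccccc1 | intermediate
15 | 1-[2-(benzyloxy)-4-tert-butoxy-3,6-dihydroxyphenyl]ethan-1-one | CC(=O)c1c(O)cc(OC(C)(C)C)c(O)c1OCc1ccccc1 | intermediate
16 | 1-[2,3-bis(benzyloxy)-4-tert-butoxy-6-hydroxyphenyl]ethan-1-one | CC(=O)c1c(O)cc(OC(C)(C)C)c(OCc2ccccc2)c1OCc1ccccc1 | intermediate
17 | 4-(benzyloxy)benzoyl chloride | O=C(Cl)c1ccc(OCc2ccccc2)cc1 | starting material
18 | 1-[2,3-bis(benzyloxy)-4-tert-butoxy-6-hydroxyphenyl]-3-[4-(benzyloxy)phenyl]propane-1,3-dione | O=C(CC(=O)c1ccc(OCc2ccccc2)cc1)c1c(O)cc(OC(C)(C)C)c(OCc2ccccc2)c1OCc1ccccc1 | intermediate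
19 | 5,6-bis(benzyloxy)-2-[4-(benzyloxy)phenyl]-7-tert-butoxy-4H-chromen-4-one | O=c1cc(-c2ccc(OCc3ccccc3)cc2)oc2cc(OC(C)(C)C)c(OCc3ccccc3)c(OCc3ccccc3)c12 | intermediate
20 | 5,6-bis(benzyloxy)-2-[4-(benzyloxy)phenyl]-7-tert-butoxy-2,3-epoxy-2,3-dihydro-4H-chromen-4-one (cis-fused, racemic, one enantiomer drawn) | O=C1[C@@H]2O[C@]2(c2ccc(OCc3ccccc3)cc2)Oc2cc(OC(C)(C)C)c(OCc3ccccc3)c(OCc3ccccc3)c12 | intermediate (not isolated)
21 | 5,6-bis(benzyloxy)-2-[4-(benzyloxy)phenyl]-7-tert-butoxy-3-hydroxy-4H-chromen-4-one | O=c1c(O)c(-c2ccc(OCc3ccccc3)cc2)oc2cc(OC(C)(C)C)c(OCc3ccccc3)c(OCc3ccccc3)c12 | intermediate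
22 | 3,5,6-tris(benzyloxy)-2-[4-(benzyloxy)phenyl]-7-tert-butoxy-4H-chromen-4-one | O=c1c(OCc2ccccc2)c(-c2ccc(OCc3ccccc3)cc2)oc2cc(OC(C)(C)C)c(OCc3ccccc3)c(OCc3ccccc3)c12 | intermediate
23 | 3,5,6-tris(benzyloxy)-2-[4-(benzyloxy)phenyl]-7-hydroxy-4H-chromen-4-one | O=c1c(OCc2ccccc2)c(-c2ccc(OCc3ccccc3)cc2)oc2cc(O)c(OCc3ccccc3)c(OCc3ccccc3)c12 | intermediate
24 | triethylammonium 3,5,6-tris(benzyloxy)-2-[4-(benzyloxy)phenyl]-4-oxo-4H-chromen-7-yl sulfate | CC[NH+](CC)CC.O=c1c(OCc2ccccc2)c(-c2ccc(OCc3ccccc3)cc2)oc2cc(OS(=O)(=O)[O-])c(OCc3ccccc3)c(OCc3ccccc3)c12 | intermediate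
25 | triethylammonium 3,5,6-trihydroxy-2-(4-hydroxyphenyl)-4-oxo-4H-chromen-7-yl sulfate | CC[NH+](CC)CC.O=c1c(O)c(-c2ccc(O)cc2)oc2cc(OS(=O)(=O)[O-])c(O)c(O)c12 | intermediate (not isolated)
26 | 3,5,6-trihydroxy-2-(4-hydroxyphenyl)-4-oxo-4H-chromen-7-yl hydrogen sulfate | O=c1c(O)c(-c2ccc(O)cc2)oc2cc(OS(=O)(=O)O)c(O)c(O)c12 | target

## Step count and least certain steps

Total step count: 13. Longest linear sequence: 13 steps, from squaric acid 1 to target 26.

**Step 4 (key step).** The most likely failures are inward rotation of the hydroxyl during ring opening, after which the ketene is captured by its own hydroxyl; thermal loss of isobutene from the tert-butyl enol ether before ring opening; and air oxidation of the electron-rich hydroquinone or its addition to the neighbouring enol ether during isolation. The fallback changes the substrate so that the carbinol oxygen is capped. It sets out from 11, which is silylated with 1-(trimethylsilyl)imidazole in CH2Cl2 to 3-(benzyloxy)-4-(1-tert-butoxyethenyl)-2-(1-ethoxyethenyl)-4-[(trimethylsilyl)oxy]cyclobut-2-en-1-one F1. A silyloxy group rotates outward just as reliably and cannot add to the ketene. Thermolysis in toluene at 110 °C should give the mono-protected, less oxidisable 3-(benzyloxy)-5-tert-butoxy-2-(1-ethoxyethenyl)-4-[(trimethylsilyl)oxy]phenol F2. The aqueous acid of step 5 then removes the silyl group together with the enol ether, and the route is rejoined at 15.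

**Step 2.** The trifluoroacetic acid set free at the quench may protonate and hydrolyse the ethoxyvinyl group, or the allyl cation may be captured at the wrong terminus. The fallback replaces addition and transposition by a cross-coupling and sets out from 1. Oxalyl chloride with catalytic DMF gives 3,4-dichlorocyclobut-3-ene-1,2-dione F3, and one equivalent of benzyl alcohol 2 gives 3-(benzyloxy)-4-chlorocyclobut-3-ene-1,2-dione F4. Stille coupling of F4 with tributyl(1-ethoxyethenyl)stannane (PdCl2(PPh3)2, CuI, MeCN, rt) installs the ethoxyvinyl group under neutral conditions and rejoins the route at 8.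

**Step 6.** Alkylation may occur at both phenols, or stall at the crowded O6 between the benzyloxy and tert-butoxy groups, and the hydroquinone dianion may be oxidised under base. The fallback removes the selectivity question by postponing the benzylation and sets out from 15. With 4.2 equivalents of LiN(SiMe3)2 and one equivalent of 17, the trianion is acylated at carbon to give 1-[2-(benzyloxy)-4-tert-butoxy-3,6-dihydroxyphenyl]-3-[4-(benzyloxy)phenyl]propane-1,3-dione F5. Cyclodehydration with NaOAc in AcOH gives 5-(benzyloxy)-2-[4-(benzyloxy)phenyl]-7-tert-butoxy-6-hydroxy-4H-chromen-4-one F6, in which O6 is the only free hydroxyl. Benzylation (BnBr, K2CO3, DMF) rejoins the route at 19.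

**Step 8.** Hot acetic acid may cleave the tert-butyl ether on O7 before the ring has closed. The fallback accepts that loss and changes the O7 protecting group; it sets out from 18.
- CF3CO2H in CH2Cl2 at room temperature closes the ring and removes the tert-butyl group, giving 5,6-bis(benzyloxy)-2-[4-(benzyloxy)phenyl]-7-hydroxy-4H-chromen-4-one F7.
- Chloromethyl methyl ether and iPr2NEt give 5,6-bis(benzyloxy)-2-[4-(benzyloxy)phenyl]-7-(methoxymethoxy)-4H-chromen-4-one F8.
- Dimethyldioxirane gives the epoxide 5,6-bis(benzyloxy)-2-[4-(benzyloxy)phenyl]-7-(methoxymethoxy)-2,3-epoxy-2,3-dihydro-4H-chromen-4-one F9 (not isolated), which mild acid opens to 5,6-bis(benzyloxy)-2-[4-(benzyloxy)phenyl]-3-hydroxy-7-(methoxymethoxy)-4H-chromen-4-one F10.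
- Benzylation gives 3,5,6-tris(benzyloxy)-2-[4-(benzyloxy)phenyl]-7-(methoxymethoxy)-4H-chromen-4-one F11.
- Dilute HCl in MeOH/THF removes the acetal and rejoins the route at 23.

**Step 9.** Epoxidation of the electron-poor C2=C3 bond may be slow enough for the dioxirane to attack benzylic C–H bonds or ring A instead, and the acid used to open the epoxide may start to remove the tert-butyl group. The fallback replaces electrophilic oxidation by deprotonation and sets out from 19. LiN(iPr)2 in THF at −78 °C removes the C3 hydrogen, B(OMe)3 traps the anion as dimethyl {5,6-bis(benzyloxy)-2-[4-(benzyloxy)phenyl]-7-tert-butoxy-4-oxo-4H-chromen-3-yl}boronate F12 (not isolated), and H2O2 in AcOH oxidises the C–B bond, rejoining the route at 21.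

## Further compounds

F1 | step 4 | 3-(benzyloxy)-4-(1-tert-butoxyethenyl)-2-(1-ethoxyethenyl)-4-[(trimethylsilyl)oxy]cyclobut-2-en-1-one (racemic) | C=C(OCC)C1=C(OCc2ccccc2)C(O[Si](C)(C)C)(C(=C)OC(C)(C)C)C1=O
F2 | step 4 | 3-(benzyloxy)-5-tert-butoxy-2-(1-ethoxyethenyl)-4-[(trimethylsilyl)oxy]phenol | C=C(OCC)c1c(O)cc(OC(C)(C)C)c(O[Si](C)(C)C)c1OCc1ccccc1
F3 | step 2 | 3,4-dichlorocyclobut-3-ene-1,2-dione | O=C1C(=O)C(Cl)=C1Cl
F4 | step 2 | 3-(benzyloxy)-4-chlorocyclobut-3-ene-1,2-dione | O=C1C(=O)C(OCc2ccccc2)=C1Cl
F5 | step 6 | 1-[2-(benzyloxy)-4-tert-butoxy-3,6-dihydroxyphenyl]-3-[4-(benzyloxy)phenyl]propane-1,3-dione | O=C(CC(=O)c1ccc(OCc2ccccc2)cc1)c1c(O)cc(OC(C)(C)C)c(O)c1OCc1ccccc1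
F6 | step 6 | 5-(benzyloxy)-2-[4-(benzyloxy)phenyl]-7-tert-butoxy-6-hydroxy-4H-chromen-4-one | O=c1cc(-c2ccc(OCc3ccccc3)cc2)oc2cc(OC(C)(C)C)c(O)c(OCc3ccccc3)c12
F7 | step 8 | 5,6-bis(benzyloxy)-2-[4-(benzyloxy)phenyl]-7-hydroxy-4H-chromen-4-one | O=c1cc(-c2ccc(OCc3ccccc3)cc2)oc2cc(O)c(OCc3ccccc3)c(OCc3ccccc3)c12
F8 | step 8 | 5,6-bis(benzyloxy)-2-[4-(benzyloxy)phenyl]-7-(methoxymethoxy)-4H-chromen-4-one | O=c1cc(-c2ccc(OCc3ccccc3)cc2)oc2cc(OCOC)c(OCc3ccccc3)c(OCc3ccccc3)c12
F9 | step 8 | 5,6-bis(benzyloxy)-2-[4-(benzyloxy)phenyl]-7-(methoxymethoxy)-2,3-epoxy-2,3-dihydro-4H-chromen-4-one (cis-fused, racemic, one enantiomer drawn) | O=C1[C@@H]2O[C@]2(c2ccc(OCc3ccccc3)cc2)Oc2cc(OCOC)c(OCc3ccccc3)c(OCc3ccccc3)c12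
F10 | step 8 | 5,6-bis(benzyloxy)-2-[4-(benzyloxy)phenyl]-3-hydroxy-7-(methoxymethoxy)-4H-chromen-4-one | O=c1c(O)c(-c2ccc(OCc3ccccc3)cc2)oc2cc(OCOC)c(OCc3ccccc3)c(OCc3ccccc3)c12
F11 | step 8 | 3,5,6-tris(benzyloxy)-2-[4-(benzyloxy)phenyl]-7-(methoxymethoxy)-4H-chromen-4-one | O=c1c(OCc2ccccc2)c(-c2ccc(OCc3ccccc3)cc2)oc2cc(OCOC)c(OCc3ccccc3)c(OCc3ccccc3)c12
F12 | step 9 | dimethyl {5,6-bis(benzyloxy)-2-[4-(benzyloxy)phenyl]-7-tert-butoxy-4-oxo-4H-chromen-3-yl}boronate | COB(OC)c1c(-c2ccc(OCc3ccccc3)cc2)oc2cc(OC(C)(C)C)c(OCc3ccccc3)c(OCc3ccccc3)c2c1=O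
A1 | alternative 1 | 2-(benzyloxy)-1-[3-(benzyloxy)-6-bromo-2,4-bis(methoxymethoxy)phenyl]-3-[4-(benzyloxy)phenyl]propane-1,3-dione (racemic, enolisable) | O=C(C(OCc1ccccc1)C(=O)c1ccc(OCc2ccccc2)cc1)c1c(Br)cc(OCOC)c(OCc2ccccc2)c1OCOC
A2 | alternative 1 | 3,6-bis(benzyloxy)-2-[4-(benzyloxy)phenyl]-5,7-bis(methoxymethoxy)-4H-chromen-4-one | O=c1c(OCc2ccccc2)c(-c2ccc(OCc3ccccc3)cc2)oc2cc(OCOC)c(OCc3ccccc3)c(OCOC)c12
A3 | alternative 2 | 3-(benzyloxy)-6-{1-[4-(benzyloxy)phenyl]-2-oxoethoxy}-2,4-bis(methoxymethoxy)benzaldehyde (racemic) | O=Cc1c(OC(C=O)c2ccc(OCc3ccccc3)cc2)cc(OCOC)c(OCc2ccccc2)c1OCOC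
A4 | alternative 2 | trans-6-(benzyloxy)-2-[4-(benzyloxy)phenyl]-3-hydroxy-5,7-bis(methoxymethoxy)chroman-4-one (racemic, one enantiomer drawn) | O=C1c2c(OCOC)c(OCc3ccccc3)c(OCOC)cc2O[C@@H](c2ccc(OCc3ccccc3)cc2)[C@@H]1O
A5 | alternative 3 | (2E)-2-(benzyloxy)-3-[4-(benzyloxy)phenyl]-3-[4-(benzyloxy)-3,5-bis(prop-2-enyloxy)phenoxy]prop-2-enoic acid | OC(=O)/C(OCc1ccccc1)=C(\Oc1cc(OCC=C)c(OCc2ccccc2)c(OCC=C)c1)c1ccc(OCc2ccccc2)cc1
A6 | alternative 3 | 3,6-bis(benzyloxy)-2-[4-(benzyloxy)phenyl]-5,7-bis(prop-2-enyloxy)-4H-chromen-4-one | O=c1c(OCc2ccccc2)c(-c2ccc(OCc3ccccc3)cc2)oc2cc(OCC=C)c(OCc3ccccc3)c(OCC=C)c12
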